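**Strategy.** With the chain numbered C1 (CH2 on the 4-hydroxyphenyl ring B) to C7 (CH2 on the guaiacyl ring A), the C3 oxygen and the benzylic C7 are 1,5-related. C3–C7 can therefore be tied up for a while in a tetrahydropyran (O, C3, C4, C5, C6, C7). A bromide-terminated Prins cyclisation of a tyrosine-derived C1–C6 homoallylic alcohol (free C3–OH, benzylated C2–OH, terminal C5=C6) with O-benzylvanillin makes C7–O, C6–C7 and C5–Br at once and relays the C3 configuration to C5. Acetate inversion at C5 then gives the 3,5-syn pattern, and hydrogenolysis reopens the ring at the benzylic C7–O bond together with all benzyl ethers.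

Key step: step 5

Remark: the target is read as (2S,3S,5S)-7-(4-hydroxy-3-methoxyphenyl)-1-(4-hydroxyphenyl)heptane-2,3,5-triol, with all three hydroxyls syn in the zigzag drawing. Chain locants C1–C7 are used for all intermediates, and pyran locants appear only inside names. O-Benzyl-L-tyrosine, allyltributylstannane and 4-(benzyloxy)-3-methoxybenzaldehyde are taken as purchased.

**Step 1**
Reactants: 1 O-benzyl-L-tyrosine, (S)-2-amino-3-[4-(benzyloxy)phenyl]propanoic acid
Product: 2 (S)-3-[4-(benzyloxy)phenyl]-2-hydroxypropanoic acid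
Conditions: NaNO2, 1 M H2SO4, 1,4-dioxane–H2O, 0 °C to rt
Reagents that add atoms: water, O
Why: Diazotisation of the α-amino acid, in which the neighbouring carboxylate expels N2 to give an α-lactone that water opens, so two inversions leave C2 with net retention as (S), while the aryl benzyl ether is inert to cold dilute acid.

**Step 2**
Reactants: 2 (S)-3-[4-(benzyloxy)phenyl]-2-hydroxypropanoic acid
Product: 3 benzyl (S)-2-(benzyloxy)-3-[4-(benzyloxy)phenyl]propanoate
Conditions: BnBr (3 equiv), Ag2O (2.5 equiv), CH2Cl2, rt, dark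
Reagents that add atoms: benzyl bromide, BrCc1ccccc1
Why: Purdie-type alkylation, in which the silver carboxylate is benzylated to the ester and the α-hydroxyl to the ether under essentially neutral conditions, avoiding the enolisation at C2 that a strong base would risk.

**Step 3**
Reactants: 3 benzyl (S)-2-(benzyloxy)-3-[4-(benzyloxy)phenyl]propanoate
Product: 4 (S)-2-(benzyloxy)-3-[4-(benzyloxy)phenyl]propanal
Conditions: iBu2AlH (1.1 equiv), CH2Cl2, −78 °C; MeOH, aq. potassium sodium tartrate; short silica plug, used at once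
Reagents that add atoms: none
Why: Partial reduction of an α-alkoxy ester at −78 °C should stop at the chelated aluminium hemiacetal, which releases the aldehyde only on work-up, so over-reduction and epimerisation at C2 are kept small.

**Step 4**
Reactants: 4 (S)-2-(benzyloxy)-3-[4-(benzyloxy)phenyl]propanal; 5 allyltributylstannane
Product: 6 (2S,3S)-2-(benzyloxy)-1-[4-(benzyloxy)phenyl]hex-5-en-3-ol
Conditions: MgBr2·OEt2 (2.5 equiv), CH2Cl2, −25 °C to 0 °C
Reagents that add atoms: none
Why: Keck allylation under Cram-chelate control, in which MgBr2 bridges the aldehyde oxygen and the C2 benzyloxy oxygen and the stannane attacks the face opposite the C1 arylmethyl group, setting C3 as (S) in a 2,3-syn relationship.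

**Step 5**
Reactants: 6 (2S,3S)-2-(benzyloxy)-1-[4-(benzyloxy)phenyl]hex-5-en-3-ol; 7 4-(benzyloxy)-3-methoxybenzaldehyde (O-benzylvanillin)
Product: 8 all-cis (2R,4R,6S)-2-[4-(benzyloxy)-3-methoxyphenyl]-4-bromo-6-{(1S)-1-(benzyloxy)-2-[4-(benzyloxy)phenyl]ethyl}tetrahydro-2H-pyran (pyran C2 = chain C7, pyran C4 = chain C5, pyran C6 = chain C3)
Conditions: InBr3 (10 mol%), Me3SiBr (1.2 equiv), CH2Cl2, −78 °C to 0 °C
Reagents that add atoms: bromotrimethylsilane, C[Si](C)(C)Br
Why: The C3–OH adds to aldehyde 7 and the resulting hemiacetal is ionised by Me3SiBr/InBr3 to an (E)-oxocarbenium ion conjugated with ring A (C7–O bond), which the C5=C6 alkene attacks through a chair transition state (C6–C7 bond) before bromide caps the C5 cation (C5–Br bond). The closest known reaction type is the halide-terminated Prins cyclisation of homoallylic alcohols with aryl aldehydes under metal halide/silyl halide promotion, which gives all-cis 4-halo-2,6-disubstituted tetrahydropyrans. The one new ring (O, C3, C4, C5, C6, C7) closes in a 6-endo-trig cation–olefin mode. C7 is controlled by the (E)-oxocarbenium geometry in a chair that keeps both the aryl group and the C3 side chain equatorial (2,6-cis), and C5 by equatorial capture of the chair cation by bromide, so both new centres are relayed from C3. The step needs the all-cis outcome (C5–Br cis to the C3 side chain, the 3,5-anti arrangement that the next step inverts) and an intact C3 centre; the aryl-conjugated oxocarbenium lies well below its oxonia-Cope isomer, which the electron-withdrawing C2 benzyloxy group destabilises further, and low temperature with a soluble bromide source keeps capture faster than allyl exchange. C7 is erased later, so only the C3-to-C5 relay matters, and the benzyl and methyl ethers should tolerate Me3SiBr at or below 0 °C.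

**Step 6**
Reactants: 8 all-cis (2R,4R,6S)-2-[4-(benzyloxy)-3-methoxyphenyl]-4-bromo-6-{(1S)-1-(benzyloxy)-2-[4-(benzyloxy)phenyl]ethyl}tetrahydro-2H-pyran
Product: 10 (2R,4S,6S)-2-[4-(benzyloxy)-3-methoxyphenyl]-6-{(1S)-1-(benzyloxy)-2-[4-(benzyloxy)phenyl]ethyl}tetrahydro-2H-pyran-4-ol (hydroxyl axial, trans to both ring substituents), via C5 acetate 9 (not isolated)
Conditions: CsOAc (5 equiv), 18-crown-6 (2 equiv), toluene, 90 °C; then K2CO3, MeOH, rt
Reagents that add atoms: caesium acetate, CC(=O)[O-].[Cs+]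
Why: SN2 displacement of the equatorial secondary bromide by crown-activated acetate should proceed with inversion to the axial C5 acetate (an equatorial leaving group has no antiperiplanar ring hydrogen, which disfavours E2), and base-catalysed transesterification then frees the C5–OH, now 3,5-syn to the oxygen on C3.

**Step 7**
Reactants: 10 (2R,4S,6S)-2-[4-(benzyloxy)-3-methoxyphenyl]-6-{(1S)-1-(benzyloxy)-2-[4-(benzyloxy)phenyl]ethyl}tetrahydro-2H-pyran-4-ol
Product: 11 (2S,3S,5S)-7-(4-hydroxy-3-methoxyphenyl)-1-(4-hydroxyphenyl)heptane-2,3,5-triol (target)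
Conditions: H2 (4 bar), Pd(OH)2 on carbon, EtOH, cat. HCl, rt
Reagents that add atoms: none
Why: Catalytic hydrogenolysis should remove the three benzyl ethers and, once the ring A phenol is free, cleave the activated benzylic C7–O ring bond (helped by trace acid through the p-quinone methide), whereas the non-benzylic C2–O, C3–O and C5–O bonds stay, so no stereocentre is touched.

**Compound list**
1 | O-benzyl-L-tyrosine, (S)-2-amino-3-[4-(benzyloxy)phenyl]propanoic acid | N[C@@H](Cc1ccc(OCc2ccccc2)cc1)C(=O)O | starting material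
2 | (S)-3-[4-(benzyloxy)phenyl]-2-hydroxypropanoic acid | O[C@@H](Cc1ccc(OCc2ccccc2)cc1)C(=O)O | intermediate
3 | benzyl (S)-2-(benzyloxy)-3-[4-(benzyloxy)phenyl]propanoate | O=C(OCc1ccccc1)[C@@H](OCc1ccccc1)Cc1ccc(OCc2ccccc2)cc1 | intermediate
4 | (S)-2-(benzyloxy)-3-[4-(benzyloxy)phenyl]propanal | O=C[C@@H](OCc1ccccc1)Cc1ccc(OCc2ccccc2)cc1 | intermediate
5 | allyltributylstannane | C=CC[Sn](CCCC)(CCCC)CCCC | starting material
6 | (2S,3S)-2-(benzyloxy)-1-[4-(benzyloxy)phenyl]hex-5-en-3-ol | C=CC[C@H](O)[C@@H](OCc1ccccc1)Cc1ccc(OCc2ccccc2)cc1 | intermediate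
7 | 4-(benzyloxy)-3-methoxybenzaldehyde (O-benzylvanillin) | COc1cc(C=O)ccc1OCc1ccccc1 | starting material
8 | all-cis (2R,4R,6S)-2-[4-(benzyloxy)-3-methoxyphenyl]-4-bromo-6-{(1S)-1-(benzyloxy)-2-[4-(benzyloxy)phenyl]ethyl}tetrahydro-2H-pyran | COc1cc([C@H]2C[C@@H](Br)C[C@H](O2)[C@@H](OCc3ccccc3)Cc3ccc(OCc4ccccc4)cc3)ccc1OCc1ccccc1 | intermediate
9 | (2R,4S,6S)-2-[4-(benzyloxy)-3-methoxyphenyl]-6-{(1S)-1-(benzyloxy)-2-[4-(benzyloxy)phenyl]ethyl}tetrahydro-2H-pyran-4-yl acetate (acetate axial) | COc1cc([C@H]2C[C@H](OC(C)=O)C[C@H](O2)[C@@H](OCc3ccccc3)Cc3ccc(OCc4ccccc4)cc3)ccc1OCc1ccccc1 | intermediate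
10 | (2R,4S,6S)-2-[4-(benzyloxy)-3-methoxyphenyl]-6-{(1S)-1-(benzyloxy)-2-[4-(benzyloxy)phenyl]ethyl}tetrahydro-2H-pyran-4-ol (hydroxyl axial) | COc1cc([C@H]2C[C@H](O)C[C@H](O2)[C@@H](OCc3ccccc3)Cc3ccc(OCc4ccccc4)cc3)ccc1OCc1ccccc1 | intermediate
11 | (2S,3S,5S)-7-(4-hydroxy-3-methoxyphenyl)-1-(4-hydroxyphenyl)heptane-2,3,5-triol | COc1cc(CC[C@H](O)C[C@H](O)[C@@H](O)Cc2ccc(O)cc2)ccc1O | target

**Step count**
Total steps: 7. Longest linear sequence: 7 (from 1 to 11).

**Steps most likely to fail**

Step 5. What may go wrong: allyl exchange through oxonia-Cope rearrangement, partial axial capture of bromide that erodes the C5 configuration, or loss of a benzyl ether to the silyl bromide. The fallback is a segment-coupling Prins reaction that generates the same oxocarbenium ion without free aldehyde or water. Setting out from 6, esterification with 4-(benzyloxy)-3-methoxybenzoic acid (DCC, DMAP, CH2Cl2) gives (2S,3S)-2-(benzyloxy)-1-[4-(benzyloxy)phenyl]hex-5-en-3-yl 4-(benzyloxy)-3-methoxybenzoate F1. Reductive acetylation (iBu2AlH, CH2Cl2, −78 °C; then Ac2O, pyridine, DMAP) gives the α-acetoxy ether [4-(benzyloxy)-3-methoxyphenyl]{[(2S,3S)-2-(benzyloxy)-1-[4-(benzyloxy)phenyl]hex-5-en-3-yl]oxy}methyl acetate F2 as a mixture at the acetal carbon. SnBr4 in CH2Cl2 at −78 °C should then ionise F2 and close the ring with equatorial bromide, coming back to the route at 8.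

Step 6. What may go wrong: E2 elimination to dihydropyrans, or a sluggish substitution at the secondary ring carbon. The fallback sets the axial C5 oxygen by oxidation and reduction and so needs no substitution at carbon. Setting out from 6 and 7, an oxygen-terminated Prins cyclisation with CF3CO2H in CH2Cl2 should give the all-cis (2R,4R,6S)-2-[4-(benzyloxy)-3-methoxyphenyl]-6-{(1S)-1-(benzyloxy)-2-[4-(benzyloxy)phenyl]ethyl}tetrahydro-2H-pyran-4-yl trifluoroacetate F3. K2CO3 in MeOH cleaves it to the equatorial alcohol (2R,4R,6S)-2-[4-(benzyloxy)-3-methoxyphenyl]-6-{(1S)-1-(benzyloxy)-2-[4-(benzyloxy)phenyl]ethyl}tetrahydro-2H-pyran-4-ol F4. Dess–Martin periodinane oxidation gives (2R,6S)-2-[4-(benzyloxy)-3-methoxyphenyl]-6-{(1S)-1-(benzyloxy)-2-[4-(benzyloxy)phenyl]ethyl}tetrahydro-4H-pyran-4-one F5. LiBH(s-Bu)3 in THF at −78 °C should deliver hydride from the equatorial side and give the axial alcohol, coming back to the route at 10.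

Step 7. What may go wrong: the benzyl ethers are removed but the cyclic benzylic ether resists hydrogenolysis, so the tetrahydropyran survives. The fallback cleaves C7–O by ionic hydrogenation while ring A is still O-benzylated. Setting out from 10, Et3SiH with CF3CO2H in CH2Cl2 at −20 to 0 °C should open the ring to the ring A-stabilised C7 cation, which the silane reduces irreversibly. After a K2CO3/MeOH wash to remove any trifluoroacetate esters, this gives (2S,3S,5S)-2-(benzyloxy)-1-[4-(benzyloxy)phenyl]-7-[4-(benzyloxy)-3-methoxyphenyl]heptane-3,5-diol F6. Ordinary debenzylation (H2, Pd/C, EtOH) then comes back to the route at 11.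

**Further compounds**
F1 | step 5 | (2S,3S)-2-(benzyloxy)-1-[4-(benzyloxy)phenyl]hex-5-en-3-yl 4-(benzyloxy)-3-methoxybenzoate | C=CC[C@H](OC(=O)c1ccc(OCc2ccccc2)c(OC)c1)[C@@H](OCc1ccccc1)Cc1ccc(OCc2ccccc2)cc1
F2 | step 5 | [4-(benzyloxy)-3-methoxyphenyl]{[(2S,3S)-2-(benzyloxy)-1-[4-(benzyloxy)phenyl]hex-5-en-3-yl]oxy}methyl acetate (both acetal epimers) | C=CC[C@H](OC(OC(C)=O)c1ccc(OCc2ccccc2)c(OC)c1)[C@@H](OCc1ccccc1)Cc1ccc(OCc2ccccc2)cc1
F3 | step 6 | (2R,4R,6S)-2-[4-(benzyloxy)-3-methoxyphenyl]-6-{(1S)-1-(benzyloxy)-2-[4-(benzyloxy)phenyl]ethyl}tetrahydro-2H-pyran-4-yl trifluoroacetate | COc1cc([C@H]2C[C@@H](OC(=O)C(F)(F)F)C[C@H](O2)[C@@H](OCc3ccccc3)Cc3ccc(OCc4ccccc4)cc3)ccc1OCc1ccccc1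
F4 | step 6 | (2R,4R,6S)-2-[4-(benzyloxy)-3-methoxyphenyl]-6-{(1S)-1-(benzyloxy)-2-[4-(benzyloxy)phenyl]ethyl}tetrahydro-2H-pyran-4-ol | COc1cc([C@H]2C[C@@H](O)C[C@H](O2)[C@@H](OCc3ccccc3)Cc3ccc(OCc4ccccc4)cc3)ccc1OCc1ccccc1
F5 | step 6 | (2R,6S)-2-[4-(benzyloxy)-3-methoxyphenyl]-6-{(1S)-1-(benzyloxy)-2-[4-(benzyloxy)phenyl]ethyl}tetrahydro-4H-pyran-4-one | COc1cc([C@H]2CC(=O)C[C@H](O2)[C@@H](OCc3ccccc3)Cc3ccc(OCc4ccccc4)cc3)ccc1OCc1ccccc1
F6 | step 7 | (2S,3S,5S)-2-(benzyloxy)-1-[4-(benzyloxy)phenyl]-7-[4-(benzyloxy)-3-methoxyphenyl]heptane-3,5-diol | COc1cc(CC[C@H](O)C[C@H](O)[C@@H](OCc2ccccc2)Cc2ccc(OCc3ccccc3)cc2)ccc1OCc1ccccc1
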